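**Retrosynthetic overview**

1. The target (2R,3R, 2,3-cis) is cut at the C3–O acyl bond into protected epicatechin 11 and 4-O-benzylsyringic acid 12; ring A phenols are carried as TIPS ethers, all other phenols as benzyl ethers.
2. cis-Alcohol 11 comes from racemic flavan-3-one 10 by dynamic kinetic asymmetric transfer hydrogenation, which sets C2 and C3 together; 10 comes from 3-nitroflavan 8 by a Nef reaction, the nitro group being a temporary activating group that becomes the C3 oxygen.
3. Ring C is the only ring made (rings A and B are bought); it is closed at C2–C3 by a redox-neutral 1,5-hydride shift/ring closure of nitrostyrene 6.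
4. Enabling feature: C2–H lies between O1 and the 4'-oxygenated ring B (a hydridic, p-alkoxybenzyl-ether C–H) and is 1,5-related through O1–C8a–C4a to C4, which is a CH2 in the target; C2 can therefore give its hydride to C4 and then, as an oxocarbenium carbon, bond to a C3 nitronate.
5. 6 comes from aldehyde 4 and nitromethane (Henry), 4 from phenol 2 and benzylic alcohol 3 (Mitsunobu), and 2 from 2,4,6-trihydroxybenzaldehyde 1.

Key step: step 4

Assumption: the (R,R)-TsDPEN catalyst of step 6 is taken to give the (2R,3R) alcohol (acetophenone-type model with the C2 side of the ketone next to the arene ligand); should the sense of induction be the opposite, the (S,S) catalyst is used with no other change.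

**Route**

Step 1
Reactants: 1 2,4,6-trihydroxybenzaldehyde
Product: 2 2-hydroxy-4,6-bis(triisopropylsilyloxy)benzaldehyde
Conditions: TIPSCl (2.1 equiv), imidazole, DMF, 0 °C to rt
Reagents that add atoms: triisopropylsilyl chloride, CC(C)[Si](Cl)(C(C)C)C(C)C
Why: Phenol silylation that should stop at the bis-ether, because after the 4-OH and one ortho OH have reacted the last ortho OH is held in a hydrogen bond to the formyl group and is strongly deactivated.

Step 2
Reactants: 2 2-hydroxy-4,6-bis(triisopropylsilyloxy)benzaldehyde; 3 [3,4-bis(benzyloxy)phenyl]methanol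
Product: 4 2-{[3,4-bis(benzyloxy)benzyl]oxy}-4,6-bis(triisopropylsilyloxy)benzaldehyde
Conditions: PPh3, DIAD, THF, 0 °C to rt
Reagents that add atoms: none
Why: Mitsunobu etherification of an acidic salicylaldehyde-type phenol with a primary benzylic alcohol, under near-neutral conditions that leave the aryl silyl ethers in place.

Step 3
Reactants: 4 2-{[3,4-bis(benzyloxy)benzyl]oxy}-4,6-bis(triisopropylsilyloxy)benzaldehyde
Product: 6 1-{[3,4-bis(benzyloxy)benzyl]oxy}-2-[(E)-2-nitrovinyl]-3,5-bis(triisopropylsilyloxy)benzene, via nitroaldol adduct 5 (not isolated)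
Conditions: MeNO2 (solvent), NH4OAc, 90 °C
Reagents that add atoms: nitromethane, C[N+](=O)[O-]
Why: Henry condensation (nitroaldol addition, then dehydration) that should give the conjugated E-nitrostyrene as the thermodynamic alkene.

Step 4
Reactants: 6 1-{[3,4-bis(benzyloxy)benzyl]oxy}-2-[(E)-2-nitrovinyl]-3,5-bis(triisopropylsilyloxy)benzene
Product: 8 2-[3,4-bis(benzyloxy)phenyl]-3-nitro-5,7-bis(triisopropylsilyloxy)chroman (racemic, trans isomer expected to prevail), via oxocarbenium nitronate zwitterion 7 (not isolated)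
Conditions: Sc(OTf)3 (10 mol %), 4 Å MS, ClCH2CH2Cl, 60 °C
Reagents that add atoms: none
Why: Proposed new method: Sc(OTf)3 bound to the nitro group makes C4 of the nitroalkene electrophilic, and the C2–H bond of the benzylic ether, hydridic through the O1 lone pair and the para-benzyloxy group of ring B, should deliver hydride to C4 through a six-membered 1,5 transition state to give zwitterion 7 (aryl-stabilised O1=C2 oxocarbenium, scandium nitronate at C3). The nitronate carbon C3 then adds to the oxocarbenium carbon C2 (intramolecular Henry-type addition) and closes ring C in a 6-endo-trig mode with respect to the O1=C2 bond (exo with respect to the nitronate C=N bond). The closest known reaction type is the Sc(OTf)3-catalysed 1,5-hydride shift/ring closure of ortho-benzyloxy benzylidene malonates to 2-arylchroman-3,3-diesters (internal redox, tert-amino-effect type); new here is the nitroalkene as hydride acceptor, defended by the markedly higher electrophilicity of nitrostyrenes compared with benzylidene malonates and by the known hydride transfer from Hantzsch esters to nitroalkenes. The new stereocentres C2 and C3 are formed under substrate control only (trans, both substituents equatorial, expected), which suffices because C3 becomes a carbonyl carbon in step 5 and C2 is equilibrated in step 6. The selectivities needed are the site of hydride donation and C- over O-attack of the nitronate: the only hydridic C–H within 1,5 reach of C4 is the ring B benzylic one because O5 carries a silyl and not a benzyl group, and O-attack would require an eight-membered ring.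

Step 5
Reactants: 8 2-[3,4-bis(benzyloxy)phenyl]-3-nitro-5,7-bis(triisopropylsilyloxy)chroman
Product: 10 2-[3,4-bis(benzyloxy)phenyl]-5,7-bis(triisopropylsilyloxy)chroman-3-one (racemic), via potassium nitronate 9 (not isolated)
Conditions: KOtBu, THF, 0 °C; then aq. TiCl3, NH4OAc (pH 5–6), THF/H2O, 0 °C to rt
Reagents that add atoms: water, O
Why: Reductive Nef reaction (McMurry TiCl3 variant) of a secondary nitroalkane, run near neutral pH so that aryl silyl ethers, benzyl ethers and the oxidation-prone ketone should survive; the configuration at C2 is of no consequence here.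

Step 6
Reactants: 10 2-[3,4-bis(benzyloxy)phenyl]-5,7-bis(triisopropylsilyloxy)chroman-3-one
Product: 11 (2R,3R)-2-[3,4-bis(benzyloxy)phenyl]-5,7-bis(triisopropylsilyloxy)chroman-3-ol (2,3-cis)
Conditions: RuCl(p-cymene)[(R,R)-TsDPEN] (2 mol %), HCO2H/Et3N (5:2), CH2Cl2, 30 °C
Reagents that add atoms: none
Why: Noyori–Ikariya asymmetric transfer hydrogenation with dynamic kinetic resolution, in which C2–H (benzylic, alpha to the carbonyl and to O1) epimerises through the enol under Et3N, the catalyst reduces the (2R)-ketone faster, and hydride adds to C3 from the face opposite the C2 aryl group, so that both stereocentres should be set as 2,3-cis (2R,3R).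

Step 7
Reactants: 11 (2R,3R)-2-[3,4-bis(benzyloxy)phenyl]-5,7-bis(triisopropylsilyloxy)chroman-3-ol; 12 4-(benzyloxy)-3,5-dimethoxybenzoic acid
Product: 13 (2R,3R)-2-[3,4-bis(benzyloxy)phenyl]-5,7-bis(triisopropylsilyloxy)chroman-3-yl 4-(benzyloxy)-3,5-dimethoxybenzoate
Conditions: DCC, DMAP, CH2Cl2, 0 °C to rt
Reagents that add atoms: none
Why: Steglich esterification of the axial secondary alcohol, which does not touch the C3–O bond and so keeps both configurations.

Step 8
Reactants: 13 (2R,3R)-2-[3,4-bis(benzyloxy)phenyl]-5,7-bis(triisopropylsilyloxy)chroman-3-yl 4-(benzyloxy)-3,5-dimethoxybenzoate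
Product: 14 (2R,3R)-2-[3,4-bis(benzyloxy)phenyl]-5,7-dihydroxychroman-3-yl 4-(benzyloxy)-3,5-dimethoxybenzoate
Conditions: Bu4NF (TBAF), AcOH (1:1), THF, 0 °C
Reagents that add atoms: none
Why: Fluoride cleavage of aryl silyl ethers, buffered with acetic acid so that the ester is not attacked; with the 4'-oxygen still benzylated, no quinone-methide epimerisation at C2 is possible.

Step 9
Reactants: 14 (2R,3R)-2-[3,4-bis(benzyloxy)phenyl]-5,7-dihydroxychroman-3-yl 4-(benzyloxy)-3,5-dimethoxybenzoate
Product: 15 (2R,3R)-2-(3,4-dihydroxyphenyl)-5,7-dihydroxychroman-3-yl 4-hydroxy-3,5-dimethoxybenzoate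
Conditions: H2 (1 atm), Pd(OH)2/C, THF/MeOH, rt
Reagents that add atoms: none
Why: Hydrogenolysis of the three benzyl ethers under neutral conditions, which should leave the ester, the aryl methyl ethers and the ring C ether intact, as is usual for benzylated catechin esters.

**Compound list**

1 | 2,4,6-trihydroxybenzaldehyde | O=Cc1c(O)cc(O)cc1O | starting material
2 | 2-hydroxy-4,6-bis(triisopropylsilyloxy)benzaldehyde | O=Cc1c(O)cc(O[Si](C(C)C)(C(C)C)C(C)C)cc1O[Si](C(C)C)(C(C)C)C(C)C | intermediate
3 | [3,4-bis(benzyloxy)phenyl]methanol | OCc1ccc(OCc2ccccc2)c(OCc2ccccc2)c1 | starting material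
4 | 2-{[3,4-bis(benzyloxy)benzyl]oxy}-4,6-bis(triisopropylsilyloxy)benzaldehyde | O=Cc1c(OCc2ccc(OCc3ccccc3)c(OCc3ccccc3)c2)cc(O[Si](C(C)C)(C(C)C)C(C)C)cc1O[Si](C(C)C)(C(C)C)C(C)C | intermediate
5 | nitroaldol adduct, 1-aryl-2-nitroethanol derived from 4 (racemic, not isolated) | [O-][N+](=O)CC(O)c1c(OCc2ccc(OCc3ccccc3)c(OCc3ccccc3)c2)cc(O[Si](C(C)C)(C(C)C)C(C)C)cc1O[Si](C(C)C)(C(C)C)C(C)C | intermediate
6 | 1-{[3,4-bis(benzyloxy)benzyl]oxy}-2-[(E)-2-nitrovinyl]-3,5-bis(triisopropylsilyloxy)benzene | [O-][N+](=O)/C=C/c1c(OCc2ccc(OCc3ccccc3)c(OCc3ccccc3)c2)cc(O[Si](C(C)C)(C(C)C)C(C)C)cc1O[Si](C(C)C)(C(C)C)C(C)C | intermediate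
7 | oxocarbenium nitronate zwitterion formed by 1,5-hydride shift (not isolated) | [O-][N+]([O-])=CCc1c([O+]=Cc2ccc(OCc3ccccc3)c(OCc3ccccc3)c2)cc(O[Si](C(C)C)(C(C)C)C(C)C)cc1O[Si](C(C)C)(C(C)C)C(C)C | intermediate
8 | 2-[3,4-bis(benzyloxy)phenyl]-3-nitro-5,7-bis(triisopropylsilyloxy)chroman (racemic, diastereomer mixture, trans expected to prevail) | [O-][N+](=O)C1Cc2c(O[Si](C(C)C)(C(C)C)C(C)C)cc(O[Si](C(C)C)(C(C)C)C(C)C)cc2OC1c1ccc(OCc2ccccc2)c(OCc2ccccc2)c1 | intermediate
9 | potassium nitronate of 8 (not isolated) | [K+].[O-][N+]([O-])=C1Cc2c(O[Si](C(C)C)(C(C)C)C(C)C)cc(O[Si](C(C)C)(C(C)C)C(C)C)cc2OC1c1ccc(OCc2ccccc2)c(OCc2ccccc2)c1 | intermediate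
10 | 2-[3,4-bis(benzyloxy)phenyl]-5,7-bis(triisopropylsilyloxy)chroman-3-one (racemic) | O=C1Cc2c(O[Si](C(C)C)(C(C)C)C(C)C)cc(O[Si](C(C)C)(C(C)C)C(C)C)cc2OC1c1ccc(OCc2ccccc2)c(OCc2ccccc2)c1 | intermediate
11 | (2R,3R)-2-[3,4-bis(benzyloxy)phenyl]-5,7-bis(triisopropylsilyloxy)chroman-3-ol (2,3-cis) | O[C@@H]1Cc2c(O[Si](C(C)C)(C(C)C)C(C)C)cc(O[Si](C(C)C)(C(C)C)C(C)C)cc2O[C@@H]1c1ccc(OCc2ccccc2)c(OCc2ccccc2)c1 | intermediate
12 | 4-(benzyloxy)-3,5-dimethoxybenzoic acid | COc1cc(C(=O)O)cc(OC)c1OCc1ccccc1 | starting material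
13 | (2R,3R)-2-[3,4-bis(benzyloxy)phenyl]-5,7-bis(triisopropylsilyloxy)chroman-3-yl 4-(benzyloxy)-3,5-dimethoxybenzoate | COc1cc(C(=O)O[C@@H]2Cc3c(O[Si](C(C)C)(C(C)C)C(C)C)cc(O[Si](C(C)C)(C(C)C)C(C)C)cc3O[C@@H]2c2ccc(OCc3ccccc3)c(OCc3ccccc3)c2)cc(OC)c1OCc1ccccc1 | intermediate
14 | (2R,3R)-2-[3,4-bis(benzyloxy)phenyl]-5,7-dihydroxychroman-3-yl 4-(benzyloxy)-3,5-dimethoxybenzoate | COc1cc(C(=O)O[C@@H]2Cc3c(O)cc(O)cc3O[C@@H]2c2ccc(OCc3ccccc3)c(OCc3ccccc3)c2)cc(OC)c1OCc1ccccc1 | intermediate
15 | (2R,3R)-2-(3,4-dihydroxyphenyl)-5,7-dihydroxychroman-3-yl 4-hydroxy-3,5-dimethoxybenzoate | COc1cc(C(=O)O[C@@H]2Cc3c(O)cc(O)cc3O[C@@H]2c2ccc(O)c(O)c2)cc(OC)c1O | target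

**Step count and risks**

Total step count: 9. Longest linear sequence: 9 steps (1 to 15).

Steps most likely to fail:

1. Step 4 (proposed new method). Lewis-acid ionisation of the electron-rich benzyl aryl ether (C–O heterolysis and Friedel–Crafts benzylation) may outrun hydride transfer. Hydride transfer may also be too slow because ring A donates into the nitroalkene, or the oxocarbenium may be intercepted by adventitious water. Fallback by known chemistry, setting out from 2: DABCO-mediated oxa-Michael/Henry/dehydration cascade of salicylaldehyde 2 with 1,2-bis(benzyloxy)-4-[(E)-2-nitrovinyl]benzene F1 (from 3,4-bis(benzyloxy)benzaldehyde, MeNO2 and NH4OAc) should give 2-[3,4-bis(benzyloxy)phenyl]-3-nitro-5,7-bis(triisopropylsilyloxy)-2H-chromene F2. Conjugate reduction of its nitroalkene with NaBH4 (THF/MeOH, 0 °C) rejoins the route at 8.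

2. Step 5. The nitronate may open ring C by beta-elimination of the ring A phenoxide, N–O reduction may stall before hydrolysis, or the base may strip a silyl ether. Fallback setting out from 8: reduction of the neutral nitro compound with SnCl2·2H2O, PhSH and Et3N (MeCN, rt) should give 2-[3,4-bis(benzyloxy)phenyl]-5,7-bis(triisopropylsilyloxy)chroman-3-one oxime F3 without a free nitronate under strongly basic conditions. Transoximation with glyoxylic acid (NaOAc, aq. AcOH/THF, rt) then releases the ketone and rejoins the route at 10.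

3. Step 6. Epimerisation at C2 may be too slow relative to hydride transfer, so that the resolution is not dynamic, and enantioface discrimination may be weak for a ketone with no aryl group directly on the carbonyl carbon. Fallback setting out from 10: LiBH(s-Bu)3 (L-Selectride), THF, −78 °C, a reduction known to give the 2,3-cis alcohol from benzylated flavan-3-ones, should give racemic cis-2-[3,4-bis(benzyloxy)phenyl]-5,7-bis(triisopropylsilyloxy)chroman-3-ol F4. Separation of its enantiomers by preparative HPLC on a chiral stationary phase rejoins the route at 11.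

**Further compounds**

F1 | step 4 | 1,2-bis(benzyloxy)-4-[(E)-2-nitrovinyl]benzene | [O-][N+](=O)/C=C/c1ccc(OCc2ccccc2)c(OCc2ccccc2)c1
F2 | step 4 | 2-[3,4-bis(benzyloxy)phenyl]-3-nitro-5,7-bis(triisopropylsilyloxy)-2H-chromene (racemic) | [O-][N+](=O)C1=Cc2c(O[Si](C(C)C)(C(C)C)C(C)C)cc(O[Si](C(C)C)(C(C)C)C(C)C)cc2OC1c1ccc(OCc2ccccc2)c(OCc2ccccc2)c1
F3 | step 5 | 2-[3,4-bis(benzyloxy)phenyl]-5,7-bis(triisopropylsilyloxy)chroman-3-one oxime (racemic) | ON=C1Cc2c(O[Si](C(C)C)(C(C)C)C(C)C)cc(O[Si](C(C)C)(C(C)C)C(C)C)cc2OC1c1ccc(OCc2ccccc2)c(OCc2ccccc2)c1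
F4 | step 6 | racemic cis-2-[3,4-bis(benzyloxy)phenyl]-5,7-bis(triisopropylsilyloxy)chroman-3-ol (racemate, the 2R,3R enantiomer is drawn) | O[C@@H]1Cc2c(O[Si](C(C)C)(C(C)C)C(C)C)cc(O[Si](C(C)C)(C(C)C)C(C)C)cc2O[C@@H]1c1ccc(OCc2ccccc2)c(OCc2ccccc2)c1
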